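All runs are simulated for an exercise, noise included.

Substrate charged to this closed flask stays in it, so the percentages of its forms add to 100, and what the two followed species don't hold can be had by subtraction.

common to all: substrate 0.33 M
- grey: the very flask that is asked about, followed so far
- flask: time 15 d

- grey (time / d: open dimer / %, single ring / %): 0.0417: 18, 10; 0.104: 20, 14; 0.208: 23, 28; 0.417: 17, 32; 1.04: 6, 44; 2.00: 2, 52; 5.00: 0, 47

(standard deviation of a reading: 2 percentage points)

- percentages count the substrate that a species holds: one open dimer counts as two
- the numbers in the tables scatter with a standard deviation of 2 percentage points
- a reading or a percentage of single ring counts all its forms, free or not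

1. time up to 15 d at which open dimer stands highest
2. the amount of open dimer, in percent of the substrate charged, at that time

I read the rows from the top. In the first, at 0.0417 d, open dimer has had the least time to drain, so I divide the rate of making single ring by the rate of making open dimer, time drops out, and the readings 10% and 18% give a split, the selectivity factor, of 0.556, rough because each reading scatters by 2 percentage points. In the last row, at 5.00 d, open dimer reads 0% and single ring 47%, leaving 53.0%; if that remainder left through open dimer, the overall split is 0.887, higher than the first. I expect this rise if single ring takes one substrate and open dimer two, since the split then varies inversely with substrate. So I multiply the first split by the charge to get the crossing charge, my rough reading of the substrate concentration at which the two take substrate equally: 0.183 M. This figure reads high, since the two readings of the first row already account for 28.0% of the substrate, so that split belongs to a substrate concentration below the charge. This flask starts above it, so open dimer is favoured early. The middle rows read 20%, 23% and 17%, so I place the top between 0.104 d and 0.417 d, near 23%.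

The forecast gives 22% at 0.17 d, reasoning that “This looks like a classic intermediate”.

The flask gives 22.1% at 0.166 d, close to the forecast.

    substrate ⇌ dormant form (K = 0.410, k = 1.80 × 10⁻⁴ s⁻¹)
    substrate + open dimer → open trimer (k = 1.00 × 10⁻⁴ M⁻¹ s⁻¹)
    open dimer → ring dimer (k = 2.80 × 10⁻⁵ s⁻¹)
    crystals ⇌ single ring, rate k4*(cs4 - [single ring]) while solid is left; crystals form when [single ring] > cs4 (solubility = 0.290 M, k = 1.70 × 10⁻⁴ s⁻¹)
    2 substrate → open dimer (k = 1.40 × 10⁻⁴ M⁻¹ s⁻¹)
    substrate → single ring (k = 3.20 × 10⁻⁵ s⁻¹)

At 15.0 d this flask holds 51.7% of single ring against 11.7% of open trimer and 36.6% of ring dimer, a ratio of 1.07, about twice the first split. For the neighbour charged with 0.83 M, the crossing charge gives a split of 0.221. At 15.0 d that neighbour holds 31.3% of single ring against 25.6% of open trimer and 43.1% of ring dimer, a ratio of 0.457, again about twice that split, and its open dimer peaks at 31.7%, higher than in this flask.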